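**Retrosynthetic overview**

1. The target is read as an opened pyridine: its two aldehyde carbons are C2 and C6 of a 1,4-dihydropyridine, the CO2Me sits on C3, the stereocentre is C4, and the ethylidene is a C5 vinyl group. So 11 comes from one-pot unmasking (desilylation, N-deacylation, aqueous acid) of N-Troc dihydropyridine 8.
2. 8 comes from a catalytic enantioselective dearomative C4 addition of silyl ketene acetal 6, which already carries the hydroxytyrosol ester, to the N-Troc pyridinium salt of methyl 5-vinylnicotinate 2.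
3. 2 comes from Suzuki vinylation of methyl 5-bromonicotinate 1; 6 comes from hydroxytyrosol 3 by lipase acetylation and one-pot silylation.
4. No ring is built: the pyridine ring is bought, dearomatised (this sets C3 of the target), then opened.

Assumption: the target is taken as the open dialdehyde tautomer exactly as drawn, (2S,3S,4E) in hexenoate numbering; C2 is an enolisable α-formyl ester centre, so it can only be set in the last operation.

Abbreviations: TBS = tert-butyldimethylsilyl; Troc = 2,2,2-trichloroethoxycarbonyl.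

**Route**

Step 1
Reactants: 1 methyl 5-bromonicotinate
Product: 2 methyl 5-vinylnicotinate
Conditions: K[CH2=CHBF3] (1.2 equiv), PdCl2(dppf) (2 mol%), Et3N (3 equiv), i-PrOH/H2O 4:1, 80 °C
Reagents that add atoms: potassium vinyltrifluoroborate, C=C[B-](F)(F)F.[K+]
Why: Suzuki–Miyaura coupling of an electron-poor heteroaryl bromide with a vinyltrifluoroborate is fast and leaves the methyl ester untouched under amine base; no stereocentre is formed.

Step 2
Reactants: 3 hydroxytyrosol
Product: 4 2-(3,4-dihydroxyphenyl)ethyl acetate (hydroxytyrosol acetate)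
Conditions: vinyl acetate (5 equiv), immobilised Candida antarctica lipase B (Novozym 435), THF, 40 °C; filter, concentrate
Reagents that add atoms: vinyl acetate, CC(=O)OC=C
Why: Lipase-catalysed transesterification with an enol ester is irreversible (the vinyl alcohol leaves as acetaldehyde) and the enzyme acylates only the primary aliphatic hydroxyl, not the phenols; no stereocentre is formed.

Step 3
Reactants: 4 2-(3,4-dihydroxyphenyl)ethyl acetate
Product: 6 1-{2-[3,4-bis(tert-butyldimethylsilyloxy)phenyl]ethoxy}-1-(tert-butyldimethylsilyloxy)ethene, via bis-TBS aryl ether acetate 5 (not isolated)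
Conditions: LiN(i-Pr)2 (2.05 equiv), THF, −78 °C, then TBSCl (2.2 equiv), to 0 °C; back to −78 °C, LiN(i-Pr)2 (1.2 equiv), then TBSCl (1.3 equiv) in DMPU, to 0 °C; pentane, ice-cold water wash, high vacuum, used crude
Reagents that add atoms: tert-butyldimethylsilyl chloride, CC(C)(C)[Si](C)(C)Cl
Why: The first two equivalents of amide base can only remove the phenolic protons (pKa about 10 against about 25 for the ester), so TBSCl caps the catechol, and the third equivalent forms the acetate lithium enolate, which TBSCl with DMPU silylates on oxygen (silyl ketene acetal formation); no stereocentre is formed.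

Step 4
Reactants: 2 methyl 5-vinylnicotinate; 6 1-{2-[3,4-bis(tert-butyldimethylsilyloxy)phenyl]ethoxy}-1-(tert-butyldimethylsilyloxy)ethene
Product: 8 methyl (4R)-4-(2-{2-[3,4-bis(tert-butyldimethylsilyloxy)phenyl]ethoxy}-2-oxoethyl)-1-[(2,2,2-trichloroethoxy)carbonyl]-5-vinyl-1,4-dihydropyridine-3-carboxylate, via N-Troc pyridinium chloride 7 (not isolated)
Conditions: 2, TrocCl (1.05 equiv), t-BuOMe, 0 °C, 30 min; then 1-[trans-2-(2-methyl-5-phenylpyrrol-1-yl)cyclohexyl]-3-[1-(diisobutylamino)-3,3-dimethyl-1-oxobutan-2-yl]thiourea (10 mol%, Jacobsen's diastereomer, enantiomer chosen for the 4R product), 6 (1.5 equiv), −78 °C, 24 h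
Reagents that add atoms: 2,2,2-trichloroethyl chloroformate, ClC(=O)OCC(Cl)(Cl)Cl
Why: Proposed new method: an anion-binding-catalysed, C4-selective acyl-Mannich (Mukaiyama–Mannich-type) dearomatisation in which the thiourea binds the chloride of pyridinium chloride 7 to give a chiral contact ion pair whose arene covers one face of the cation, the soft silyl ketene acetal then attacks the vinylogous C4 position favoured for 3-alkoxycarbonyl N-acylpyridinium ions from the open Re face (C3 > C5 > H) to set 4R, and silicon leaves as TBSCl to free the catalyst; the closest known reaction types are thiourea- and triazole-catalysed additions of silyl ketene acetals to N-Troc isoquinolinium, quinolinium and pyridinium chlorides (there at the carbon next to nitrogen) and the auxiliary-controlled C4 addition of silyl ketene acetals to nicotinoyl-derived N-acylpyridinium salts.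

Step 5
Reactants: 8 methyl (4R)-4-(2-{2-[3,4-bis(tert-butyldimethylsilyloxy)phenyl]ethoxy}-2-oxoethyl)-1-[(2,2,2-trichloroethoxy)carbonyl]-5-vinyl-1,4-dihydropyridine-3-carboxylate
Product: 11 methyl (2S,3S,4E)-3-{2-[2-(3,4-dihydroxyphenyl)ethoxy]-2-oxoethyl}-2,4-diformylhex-4-enoate (the target), via desilylated N-Troc dihydropyridine 9 (not isolated), via N-H dihydropyridine 10 (not isolated)
Conditions: degassed throughout; Bu4NF (2.2 equiv)/AcOH (2.5 equiv), THF, 0 °C, 20 min; then Zn dust (10 equiv), 1 M aq. KH2PO4, 0 °C to rt, 1 h; filter; then 1 M aq. HCl to pH 1–2, 0 °C to rt, 30 min; EtOAc extraction at pH 2, cold reversed-phase HPLC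
Reagents that add atoms: water, O
Why: Buffered fluoride removes the aryl silyl ethers, zinc cleaves the Troc carbamate by reductive β-elimination, and the freed N–H 1,4-dihydropyridine is a double enamine that undergoes enamine hydrolysis in aqueous acid: the vinyl-dienamine arm is protonated at the vinyl terminus to a conjugated iminium that gives the thermodynamically preferred (E)-2-ethylidene aldehyde, the β-enamino ester arm gives the α-formyl ester, nitrogen leaves as ammonium, C3 (the former ring C4) is not touched, and C2 is created on ketonisation as an epimerisable centre that settles under thermodynamic control, the (2S,3S) epimer being collected by cold HPLC and the 2-epimer re-equilibrated and recycled.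

**Compound list**

1 | methyl 5-bromonicotinate | COC(=O)c1cncc(Br)c1 | starting material
2 | methyl 5-vinylnicotinate | COC(=O)c1cncc(C=C)c1 | intermediate
3 | hydroxytyrosol, 4-(2-hydroxyethyl)benzene-1,2-diol | OCCc1ccc(O)c(O)c1 | starting material
4 | 2-(3,4-dihydroxyphenyl)ethyl acetate | CC(=O)OCCc1ccc(O)c(O)c1 | intermediate
5 | 2-[3,4-bis(tert-butyldimethylsilyloxy)phenyl]ethyl acetate (formed in the flask in step 3) | CC(=O)OCCc1ccc(O[Si](C)(C)C(C)(C)C)c(O[Si](C)(C)C(C)(C)C)c1 | intermediate
6 | 1-{2-[3,4-bis(tert-butyldimethylsilyloxy)phenyl]ethoxy}-1-(tert-butyldimethylsilyloxy)ethene | C=C(O[Si](C)(C)C(C)(C)C)OCCc1ccc(O[Si](C)(C)C(C)(C)C)c(O[Si](C)(C)C(C)(C)C)c1 | intermediate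
7 | 3-(methoxycarbonyl)-1-[(2,2,2-trichloroethoxy)carbonyl]-5-vinylpyridinium chloride (formed in the flask in step 4) | COC(=O)c1cc(C=C)c[n+](C(=O)OCC(Cl)(Cl)Cl)c1.[Cl-] | intermediate
8 | methyl (4R)-4-(2-{2-[3,4-bis(tert-butyldimethylsilyloxy)phenyl]ethoxy}-2-oxoethyl)-1-[(2,2,2-trichloroethoxy)carbonyl]-5-vinyl-1,4-dihydropyridine-3-carboxylate | COC(=O)C1=CN(C(=O)OCC(Cl)(Cl)Cl)C=C(C=C)[C@H]1CC(=O)OCCc1ccc(O[Si](C)(C)C(C)(C)C)c(O[Si](C)(C)C(C)(C)C)c1 | intermediate
9 | methyl (4R)-4-{2-[2-(3,4-dihydroxyphenyl)ethoxy]-2-oxoethyl}-1-[(2,2,2-trichloroethoxy)carbonyl]-5-vinyl-1,4-dihydropyridine-3-carboxylate (formed in the flask in step 5) | COC(=O)C1=CN(C(=O)OCC(Cl)(Cl)Cl)C=C(C=C)[C@H]1CC(=O)OCCc1ccc(O)c(O)c1 | intermediate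
10 | methyl (4R)-4-{2-[2-(3,4-dihydroxyphenyl)ethoxy]-2-oxoethyl}-5-vinyl-1,4-dihydropyridine-3-carboxylate (formed in the flask in step 5) | COC(=O)C1=CNC=C(C=C)[C@H]1CC(=O)OCCc1ccc(O)c(O)c1 | intermediate
11 | methyl (2S,3S,4E)-3-{2-[2-(3,4-dihydroxyphenyl)ethoxy]-2-oxoethyl}-2,4-diformylhex-4-enoate | C/C=C(/C=O)[C@@H](CC(=O)OCCc1ccc(O)c(O)c1)[C@@H](C=O)C(=O)OC | target

**Step count**

Total: 5 steps. Longest linear sequence: 4 steps (3 → 4 → 6 → 8 → 11).

**Steps most likely to fail, with fallbacks**

Step 4 (most likely). This is a new reaction: attack at C2 or C6 instead of C4 and a low enantiomeric excess are both possible, and the route is written for the thiourea enantiomer that gives the drawn configuration.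

The fallback sets the stereocentre with a chiral enolate; it sets out from 2 and 4 and comes back at 8. Pyridinium chloride 7 is made from 2 and TrocCl as before and treated in CH2Cl2 at −78 °C with the chlorotitanium enolate (TiCl4, i-Pr2NEt) of commercial 3-acetyl-4-isopropyl-1,3-thiazolidine-2-thione (enantiomer chosen for the configuration of 8). Titanium enolates add to N-acylpyridinium salts at C4, and the adduct methyl (4R)-4-[2-oxo-2-(4-isopropyl-2-thioxo-1,3-thiazolidin-3-yl)ethyl]-1-[(2,2,2-trichloroethoxy)carbonyl]-5-vinyl-1,4-dihydropyridine-3-carboxylate F1 is separated from its C4 epimer on silica. Separately, 4 is silylated (TBSCl, imidazole, DMF) to 5, isolated this time, and its acetate is removed with i-Bu2AlH (CH2Cl2, −78 °C) to give 2-[3,4-bis(tert-butyldimethylsilyloxy)phenyl]ethanol F2. Acyl transfer from the thiazolidinethione of F1 to F2 (4-(dimethylamino)pyridine, CH2Cl2) gives 8.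

Step 5. The zinc may over-reduce iminium or enal intermediates, the N–H dihydropyridine 10 may be oxidised by air back to a pyridine (which would erase the stereocentre), and the product itself is labile (C2 epimerisation, oxa-Michael ring closure).

The fallback removes the nitrogen substituent without a reducing metal; it sets out from 2 and 6 and comes back at 10. Allyl chloroformate replaces TrocCl in the key step with the same thiourea (enantiomer as required), giving through 1-(allyloxycarbonyl)-3-(methoxycarbonyl)-5-vinylpyridinium chloride F3 the dihydropyridine methyl (4R)-1-(allyloxycarbonyl)-4-(2-{2-[3,4-bis(tert-butyldimethylsilyloxy)phenyl]ethoxy}-2-oxoethyl)-5-vinyl-1,4-dihydropyridine-3-carboxylate F4. Bu4NF/AcOH then gives the catechol methyl (4R)-1-(allyloxycarbonyl)-4-{2-[2-(3,4-dihydroxyphenyl)ethoxy]-2-oxoethyl}-5-vinyl-1,4-dihydropyridine-3-carboxylate F5. Pd(PPh3)4 (zerovalent palladium, 5 mol%) with sodium p-toluenesulfinate and AcOH in degassed THF transfers the allyl group to the sulfinate and leaves 10, which is hydrolysed with aqueous HCl as in step 5.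

Step 3. The ketene acetal 6 cannot be distilled or chromatographed, so incomplete O-silylation or residual DMPU would be carried into the catalytic step.

The fallback uses a small, distillable nucleophile and forms the hydroxytyrosol ester afterwards; it sets out from 2 and 4 and comes back at 8. S-tert-butyl thioacetate is converted (LiN(i-Pr)2, TBSCl, DMPU, THF, −78 °C) into 1-(tert-butylsulfanyl)-1-(tert-butyldimethylsilyloxy)ethene F6, which is distilled and added to 7 under the conditions of step 4 to give the thioester methyl (4R)-4-[2-(tert-butylsulfanyl)-2-oxoethyl]-1-[(2,2,2-trichloroethoxy)carbonyl]-5-vinyl-1,4-dihydropyridine-3-carboxylate F7. The alcohol 2-[3,4-bis(tert-butyldimethylsilyloxy)phenyl]ethanol F2 is made from 4 through isolated 5 as described above, and AgOCOCF3-promoted acyl transfer from F7 to F2 (CH2Cl2, rt) gives 8.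

**Further compounds**

F1 | step 4 | methyl (4R)-4-[2-oxo-2-(4-isopropyl-2-thioxo-1,3-thiazolidin-3-yl)ethyl]-1-[(2,2,2-trichloroethoxy)carbonyl]-5-vinyl-1,4-dihydropyridine-3-carboxylate (auxiliary stereochemistry not shown) | COC(=O)C1=CN(C(=O)OCC(Cl)(Cl)Cl)C=C(C=C)[C@H]1CC(=O)N1C(=S)SCC1C(C)C
F2 | step 4 | 2-[3,4-bis(tert-butyldimethylsilyloxy)phenyl]ethanol | OCCc1ccc(O[Si](C)(C)C(C)(C)C)c(O[Si](C)(C)C(C)(C)C)c1
F3 | step 5 | 1-(allyloxycarbonyl)-3-(methoxycarbonyl)-5-vinylpyridinium chloride | COC(=O)c1cc(C=C)c[n+](C(=O)OCC=C)c1.[Cl-]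
F4 | step 5 | methyl (4R)-1-(allyloxycarbonyl)-4-(2-{2-[3,4-bis(tert-butyldimethylsilyloxy)phenyl]ethoxy}-2-oxoethyl)-5-vinyl-1,4-dihydropyridine-3-carboxylate | COC(=O)C1=CN(C(=O)OCC=C)C=C(C=C)[C@H]1CC(=O)OCCc1ccc(O[Si](C)(C)C(C)(C)C)c(O[Si](C)(C)C(C)(C)C)c1
F5 | step 5 | methyl (4R)-1-(allyloxycarbonyl)-4-{2-[2-(3,4-dihydroxyphenyl)ethoxy]-2-oxoethyl}-5-vinyl-1,4-dihydropyridine-3-carboxylate | COC(=O)C1=CN(C(=O)OCC=C)C=C(C=C)[C@H]1CC(=O)OCCc1ccc(O)c(O)c1
F6 | step 3 | 1-(tert-butylsulfanyl)-1-(tert-butyldimethylsilyloxy)ethene | C=C(SC(C)(C)C)O[Si](C)(C)C(C)(C)C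
F7 | step 3 | methyl (4R)-4-[2-(tert-butylsulfanyl)-2-oxoethyl]-1-[(2,2,2-trichloroethoxy)carbonyl]-5-vinyl-1,4-dihydropyridine-3-carboxylate | COC(=O)C1=CN(C(=O)OCC(Cl)(Cl)Cl)C=C(C=C)[C@H]1CC(=O)SC(C)(C)C
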